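**Retrosynthetic overview**

1. Numbering: C1 = lactone C=O, ring O between C1 and C5, C2=C3 cis, carbinols at C7/C9/C11/C15. Enabling feature: in the dihydropyranone ring the O–C1(=O) unit lies between the vinylic C2 and C5, and C5–O stands 1,3 to the C7 carbinol, so O–C1(=O) can be one CO2 and C5/C7 can share a six-membered cyclic sulfate ring.
2. Key disconnection (the only ring of the target, formed last): C1–C2 by CO2 insertion into a (Z)-alkenylcopper made from an acyclic (Z)-alkenylboronate, and O–C5 by 6-exo-tet opening of the C5,C7-cyclic sulfate with inversion, which also frees C7–OH.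
3. The inverted (5R) precursor is the normal outcome of a 1,5-anti boron aldol (C5–C6) of a C6–C26 methyl ketone with 4-(trimethylsilyl)but-3-ynal, followed by 1,3-anti reduction (C7), cyclic sulfate formation and trans-hydroboration.
4. Methyl ketone: syn C9/C11 from hemiacetal/oxa-Michael acetalisation of an enone (cross-metathesis with methyl vinyl ketone); C11 and C15 from two Brown allylborations; the C11 carbon itself from CO by hydroformylation.
5. Ring order: temporary 1,3-dioxane (step 6), temporary cyclic sulfate (step 11), dihydropyranone (step 13); the sulfate ring is consumed in step 13 and the dioxane is removed in step 14.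

Key step: step 13

Remark (assumption): the Brown allylborations are taken to follow their usual facial sense, (−)-Ipc2B(allyl) (from (+)-α-pinene) adding to the Si face of an aliphatic aldehyde and (+)-Ipc2B(allyl) to the Re face. Locants C1–C26 in all names below are those of the target chain; IPr = 1,3-bis(2,6-diisopropylphenyl)imidazol-2-ylidene.

**Route**

Step 1
Reactants: 1 dodecanal
Product: 2 (4S)-pentadec-1-en-4-ol
Conditions: (+)-Ipc2BOMe, allylMgBr, Et2O, 0 °C to rt; then 1, −78 °C; NaOH, H2O2, rt
Reagents that add atoms: allylmagnesium bromide, C=CC[Mg]Br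
Why: Brown asymmetric allylboration, in which the (+)-Ipc2B(allyl) made in the flask transfers allyl to the Re face of the aldehyde through a closed chair transition state and so sets C15 as S by reagent control.

Step 2
Reactants: 2 (4S)-pentadec-1-en-4-ol
Product: 3 (4S)-4-(tert-butyldimethylsilyloxy)pentadec-1-ene
Conditions: TBSCl, imidazole, DMF, rt
Reagents that add atoms: tert-butyldimethylsilyl chloride, CC(C)(C)[Si](C)(C)Cl
Why: Standard silyl ether protection of a secondary alcohol, which touches no stereocenter.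

Step 3
Reactants: 3 (4S)-4-(tert-butyldimethylsilyloxy)pentadec-1-ene
Product: 4 (5S)-5-(tert-butyldimethylsilyloxy)hexadecanal
Conditions: Rh(acac)(CO)2 (1 mol%), BiPhePhos, CO/H2 (1:1, 5 bar), THF, 60 °C
Reagents that add atoms: carbon monoxide, [C-]#[O+]
Why: Linear-selective rhodium-catalysed hydroformylation of a terminal alkene with a wide-bite-angle bisphosphite adds C11 as the aldehyde carbon and creates no stereocenter.

Step 4
Reactants: 4 (5S)-5-(tert-butyldimethylsilyloxy)hexadecanal
Product: 5 (4R,8S)-8-(tert-butyldimethylsilyloxy)nonadec-1-en-4-ol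
Conditions: (−)-Ipc2BOMe, allylMgBr, Et2O, 0 °C to rt; then 4, −78 °C; NaOH, H2O2, rt
Reagents that add atoms: allylmagnesium bromide, C=CC[Mg]Br
Why: Brown allylboration with the enantiomeric reagent (−)-Ipc2B(allyl), which adds to the Si face and sets C11 as R under reagent control, the remote C15 centre having no influence.

Step 5
Reactants: 5 (4R,8S)-8-(tert-butyldimethylsilyloxy)nonadec-1-en-4-ol
Product: 6 (3E,6R,10S)-10-(tert-butyldimethylsilyloxy)-6-hydroxyhenicos-3-en-2-one
Conditions: Hoveyda–Grubbs second-generation catalyst (5 mol%), methyl vinyl ketone (5 equiv), CH2Cl2, 40 °C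
Reagents that add atoms: methyl vinyl ketone, C=CC(C)=O
Why: Olefin cross-metathesis of a terminal alkene with an electron-poor enone partner should give the (E)-enone under thermodynamic control and tolerates the free homoallylic alcohol.

Step 6
Reactants: 6 (3E,6R,10S)-10-(tert-butyldimethylsilyloxy)-6-hydroxyhenicos-3-en-2-one
Product: 7 1-[(2R,4R,6R)-6-[(4S)-4-(tert-butyldimethylsilyloxy)pentadecyl]-2-methyl-1,3-dioxan-4-yl]propan-2-one (all-cis dioxane; C9/C11 ethylidene acetal)
Conditions: CH3CHO (5 equiv), Bi(NO3)3·5H2O (10 mol%), CH2Cl2, rt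
Reagents that add atoms: acetaldehyde, CC=O
Why: Two-component hemiacetal formation and intramolecular oxa-Michael addition to the enone under equilibrating conditions should give the all-equatorial cis-2,4,6-trisubstituted 1,3-dioxane, so the new C9–O bond is set syn to C11–O (and the acetal carbon R) by thermodynamic control.

Step 7
Reactants: 8 4-(trimethylsilyl)but-3-yn-1-ol
Product: 9 4-(trimethylsilyl)but-3-ynal
Conditions: Dess–Martin periodinane, NaHCO3, CH2Cl2, 0 °C; filtered and used at once
Reagents that add atoms: none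
Why: Dess–Martin oxidation under buffered, amine-free conditions should deliver the β,γ-acetylenic aldehyde without isomerisation to the allenyl aldehyde, and no stereocenter is involved.

Step 8
Reactants: 7 dioxanyl methyl ketone; 9 4-(trimethylsilyl)but-3-ynal
Product: 11 aldol adduct with (5R) carbinol and C7 ketone (C2≡C3 alkyne with SiMe3 on C2; acetal and C15 silyl ether as in 7), via dibutylboron enolate 10 (not isolated)
Conditions: Bu2BOTf, iPr2NEt, Et2O, −78 °C; then 9, −78 to −20 °C; MeOH, pH 7 buffer, H2O2, 0 °C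
Reagents that add atoms: none
Why: Boron-mediated aldol reaction of a β-alkoxy methyl ketone, in which the kinetic methyl-side dibutylboron enolate adds to the aldehyde with 1,5-anti induction from the C9 acetal oxygen and so sets the C5 carbinol as R (anti to C9–O).

Step 9
Reactants: 11 aldol adduct
Product: 12 C5/C7 anti diol (5R,7S,9S,11R,15S) with silylated alkyne
Conditions: Me4NBH(OAc)3, MeCN/AcOH (1:1), −30 °C
Reagents that add atoms: none
Why: Evans–Saksena reduction, in which the C5 hydroxyl binds the acetoxyborohydride and delivers hydride intramolecularly through a chair transition state, gives the 1,3-anti diol and thereby C7 in the configuration of the target (syn to C9–O).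

Step 10
Reactants: 12 silylated alkyne diol
Product: 13 C5/C7 anti diol (5R,7S,9S,11R,15S) with terminal alkyne C2≡C3
Conditions: K2CO3, MeOH, rt
Reagents that add atoms: none
Why: Base-mediated protodesilylation of an alkynylsilane (C–Si methanolysis) leaves the O-silyl ether, the acetal and all stereocenters untouched.

Step 11
Reactants: 13 terminal alkyne diol
Product: 15 C5,C7-cyclic sulfate (1,3,2-dioxathiane 2,2-dioxide; 5R,7R,9R,11R,15S), via cyclic sulfite 14 (not isolated)
Conditions: SOCl2, Et3N, CH2Cl2, 0 °C; then RuCl3·xH2O (1 mol%), NaIO4, MeCN/H2O, 0 °C, 15 min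
Reagents that add atoms: thionyl chloride, O=S(Cl)Cl; sodium periodate, [Na+].[O-]I(=O)(=O)=O
Why: Two-stage cyclic sulfate synthesis from a 1,3-diol (cyclic sulfite, then ruthenium tetroxide-catalysed oxidation at sulfur) keeps both C–O bonds intact, so C5 and C7 retain their configuration.

Step 12
Reactants: 15 cyclic sulfate alkyne
Product: 16 (2Z)-alkenyl pinacol boronate with C5,C7-cyclic sulfate (boron on C2)
Conditions: pinacolborane, [Rh(cod)Cl]2 (1.5 mol%), P(iPr)3 (6 mol%), Et3N, cyclohexane, rt
Reagents that add atoms: pinacolborane, CC1(C)OBOC1(C)C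
Why: Rhodium-catalysed trans-hydroboration of a terminal alkyne through a rhodium vinylidene (1,2-hydrogen shift) places boron cis to the chain and should give the (Z)-1-alkenylboronate without touching any stereocenter.

Step 13
Reactants: 16 (2Z)-alkenyl pinacol boronate cyclic sulfate
Product: 19 C7 hydroxy lactone (5S,7R,9S,11R,15S; C9/C11 acetal and C15 silyl ether retained), via potassium enoate 17 (not isolated), via lactone sulfate salt 18 (not isolated)
Conditions: [(IPr)CuCl] (5 mol%), KOtBu (1.05 equiv, added under CO2), CO2 (1 atm), THF, 0 to 60 °C; then H2SO4 (cat.), H2O (2 equiv), THF, rt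
Reagents that add atoms: carbon dioxide, O=C=O
Why: Copper–carbene-catalysed carboxylation of an alkenylboronic ester is merged with carboxylate opening of a cyclic sulfate, both close-precedent reaction types (CO2 carboxylation of alkenylboronates; invertive SN2 lactonisation of carboxylates on sulfate and sulfonate esters): (IPr)Cu–OtBu takes the alkenyl group from boron with retention of the Z geometry, CO2 inserts into the Cu–C bond to forge C1–C2, and exchange with the potassium base releases enoate 17. Its carboxylate oxygen then attacks C5 from the face opposite the departing sulfate oxygen, a 6-exo-tet closure of the dihydropyranone ring that forms O–C5 and leaves C7–O as sulfate monoester 18, which the low-water acid treatment cleaves at S–O with retention to give 19. The only new stereocenter, C5, is controlled by stereospecific inversion of the (5R) centre installed in step 8, so the easily made anti C5/C7 diol becomes the syn array of the target. Regioselectivity (C5, not C7) is secured by ring size, six-membered against an eight-membered alternative, and the cis C2=C3 geometry that the ring needs is fixed in step 12 and kept by the configurationally stable alkenylcopper. Chemoselectivity needs the base to spare the cyclic sulfate, which should be secured by its immediate capture as boronate and tert-butyl carbonate under CO2 and by the much faster intramolecular attack once the carboxylate exists.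

Step 14
Reactants: 19 C7 hydroxy lactone
Product: 20 (6S)-6-[(2R,4R,6R,10S)-2,4,6,10-tetrahydroxyhenicosyl]-5,6-dihydro-2H-pyran-2-one (target)
Conditions: TFA/H2O (9:1), CH2Cl2, 0 °C to rt
Reagents that add atoms: none
Why: Acid-mediated global deprotection (acetal hydrolysis and desilylation) breaks no bond at a stereocenter and avoids the base-induced oxa-Michael addition of the C7 hydroxyl to the enoate.

**Compound list**

1 | dodecanal | CCCCCCCCCCCC=O | starting material
2 | (4S)-pentadec-1-en-4-ol | CCCCCCCCCCC[C@H](O)CC=C | intermediate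
3 | (4S)-4-(tert-butyldimethylsilyloxy)pentadec-1-ene | CCCCCCCCCCC[C@H](O[Si](C)(C)C(C)(C)C)CC=C | intermediate
4 | (5S)-5-(tert-butyldimethylsilyloxy)hexadecanal | CCCCCCCCCCC[C@H](O[Si](C)(C)C(C)(C)C)CCCC=O | intermediate
5 | (4R,8S)-8-(tert-butyldimethylsilyloxy)nonadec-1-en-4-ol | CCCCCCCCCCC[C@H](O[Si](C)(C)C(C)(C)C)CCC[C@@H](O)CC=C | intermediate
6 | (3E,6R,10S)-10-(tert-butyldimethylsilyloxy)-6-hydroxyhenicos-3-en-2-one | CCCCCCCCCCC[C@H](O[Si](C)(C)C(C)(C)C)CCC[C@@H](O)C/C=C/C(C)=O | intermediate
7 | 1-[(2R,4R,6R)-6-[(4S)-4-(tert-butyldimethylsilyloxy)pentadecyl]-2-methyl-1,3-dioxan-4-yl]propan-2-one (all-cis dioxane) | CCCCCCCCCCC[C@H](O[Si](C)(C)C(C)(C)C)CCC[C@@H]1C[C@H](CC(C)=O)O[C@H](C)O1 | intermediate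
8 | 4-(trimethylsilyl)but-3-yn-1-ol | C[Si](C)(C)C#CCCO | starting material
9 | 4-(trimethylsilyl)but-3-ynal | C[Si](C)(C)C#CCC=O | intermediate
10 | dibutylboron enolate of 7 (C6=C7 enol borinate) | CCCCCCCCCCC[C@H](O[Si](C)(C)C(C)(C)C)CCC[C@@H]1C[C@H](CC(=C)OB(CCCC)CCCC)O[C@H](C)O1 | intermediate
11 | aldol adduct, C5 carbinol and C7 ketone (5R,9R,11R,15S; acetal carbon R; SiMe3 on C2) | CCCCCCCCCCC[C@H](O[Si](C)(C)C(C)(C)C)CCC[C@@H]1C[C@H](CC(=O)C[C@H](O)CC#C[Si](C)(C)C)O[C@H](C)O1 | intermediate
12 | C5/C7 anti diol with silylated alkyne (5R,7S,9S,11R,15S) | CCCCCCCCCCC[C@H](O[Si](C)(C)C(C)(C)C)CCC[C@@H]1C[C@H](C[C@@H](O)C[C@H](O)CC#C[Si](C)(C)C)O[C@H](C)O1 | intermediate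
13 | C5/C7 anti diol with terminal alkyne (5R,7S,9S,11R,15S) | CCCCCCCCCCC[C@H](O[Si](C)(C)C(C)(C)C)CCC[C@@H]1C[C@H](C[C@@H](O)C[C@H](O)CC#C)O[C@H](C)O1 | intermediate
14 | C5,C7-cyclic sulfite of 13 (both sulfur epimers) | CCCCCCCCCCC[C@H](O[Si](C)(C)C(C)(C)C)CCC[C@@H]1C[C@H](C[C@@H]2C[C@@H](CC#C)OS(=O)O2)O[C@H](C)O1 | intermediate
15 | C5,C7-cyclic sulfate of 13 (5R,7R,9R,11R,15S) | CCCCCCCCCCC[C@H](O[Si](C)(C)C(C)(C)C)CCC[C@@H]1C[C@H](C[C@@H]2C[C@@H](CC#C)OS(=O)(=O)O2)O[C@H](C)O1 | intermediate
16 | (2Z)-alkenyl pinacol boronate with C5,C7-cyclic sulfate (5R,7R,9R,11R,15S) | CCCCCCCCCCC[C@H](O[Si](C)(C)C(C)(C)C)CCC[C@@H]1C[C@H](C[C@@H]2C[C@@H](C/C=C\B3OC(C)(C)C(C)(C)O3)OS(=O)(=O)O2)O[C@H](C)O1 | intermediate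
17 | potassium (2Z)-enoate with C5,C7-cyclic sulfate | CCCCCCCCCCC[C@H](O[Si](C)(C)C(C)(C)C)CCC[C@@H]1C[C@H](C[C@@H]2C[C@@H](C/C=C\C(=O)[O-])OS(=O)(=O)O2)O[C@H](C)O1.[K+] | intermediate
18 | potassium C7 sulfate monoester of the lactone (5S,7R,9R,11R,15S) | CCCCCCCCCCC[C@H](O[Si](C)(C)C(C)(C)C)CCC[C@@H]1C[C@H](C[C@@H](OS(=O)(=O)[O-])C[C@@H]2CC=CC(=O)O2)O[C@H](C)O1.[K+] | intermediate
19 | C7 hydroxy lactone with C9/C11 ethylidene acetal and C15 silyl ether (5S,7R,9S,11R,15S) | CCCCCCCCCCC[C@H](O[Si](C)(C)C(C)(C)C)CCC[C@@H]1C[C@H](C[C@@H](O)C[C@@H]2CC=CC(=O)O2)O[C@H](C)O1 | intermediate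
20 | (6S)-6-[(2R,4R,6R,10S)-2,4,6,10-tetrahydroxyhenicosyl]-5,6-dihydro-2H-pyran-2-one (CNP0158746.1) | CCCCCCCCCCC[C@H](O)CCC[C@@H](O)C[C@@H](O)C[C@@H](O)C[C@@H]1CC=CC(=O)O1 | target

**Step count and risks**

Total step count: 14. Longest linear sequence: 13 (steps 1–6 and 8–14 from dodecanal; step 7 prepares the C2–C5 aldehyde).

Steps most likely to fail:

1. Step 13. Process at risk: attack of the alkoxide/carbonate base on the cyclic sulfate (substitution or elimination) before the carboxylate exists, or protodeboronation outrunning transmetalation and CO2 insertion. The fallback closes the ring through other bonds with known chemistry; it sets out from 11 and comes back at 20.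
   - Evans–Tishchenko reduction of 11 (SmI2 cat., PhCHO, THF, −10 °C) should give the C5 benzoate C7 alcohol F1 with the anti C7 carbinol.
   - TBSOTf and 2,6-lutidine give the C7 silyl ether F2.
   - K2CO3 in MeOH at 40 °C removes the benzoate and the alkynyl silane to give the homopropargylic alcohol F3.
   - H2 over Pd/CaCO3/Pb (Lindlar catalyst) with quinoline gives the homoallylic alcohol F4.
   - Mitsunobu esterification with acrylic acid (PPh3, DIAD, THF, 0 °C) inverts C5 and gives the (5S) acrylate F5.
   - Ring-closing metathesis with second-generation Grubbs catalyst (CH2Cl2, 40 °C) gives the protected lactone F6.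
   - TFA/H2O as in step 14 then gives 20.

2. Step 8. Process at risk: amine-induced isomerisation of the β,γ-acetylenic aldehyde to its allenyl isomer and self-condensation, which would erode both conversion and the 1,5-anti induction. The fallback builds the alkyne after the aldol; it sets out from 7 and comes back at 13.
   - The same boron enolate 10 is combined with anhydrous chloroacetaldehyde (a robust two-carbon aldehyde) to give the chloromethyl aldol adduct F7 by the same 1,5-anti aldol.
   - Me4NBH(OAc)3 as in step 9 gives the anti diol chloride F8.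
   - K2CO3 in MeOH at 0 °C closes the C4–C5 epoxide with retention at C5 to give the epoxy alcohol F9.
   - Lithium acetylide–ethylenediamine complex (LiC≡CH·H2NCH2CH2NH2) in DMSO at rt opens the epoxide at C4 and gives 13.

3. Step 12. Process at risk: erosion of Z selectivity by competing syn-hydroboration and slow attack of the amine on the cyclic sulfate. The fallback makes the same boronate by metathesis; it sets out from 15 and comes back at 16.
   - Semihydrogenation of 15 (H2, Pd/CaCO3/Pb, quinoline, EtOAc) gives the terminal alkene cyclic sulfate F10.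
   - Z-selective cross-metathesis with vinylboronic acid pinacol ester, using a molybdenum monoaryloxide pyrrolide alkylidene catalyst Mo(NAr)(CHCMe2Ph)(2,5-dimethylpyrrolide)(OAr′) in benzene at rt under reduced pressure, gives 16.

Further compounds
F1 | step 13 | C5 benzoate C7 alcohol from Evans–Tishchenko reduction of 11 (C5/C7 anti) | CCCCCCCCCCC[C@H](O[Si](C)(C)C(C)(C)C)CCC[C@@H]1C[C@H](C[C@@H](O)C[C@H](OC(=O)c2ccccc2)CC#C[Si](C)(C)C)O[C@H](C)O1
F2 | step 13 | C7 tert-butyldimethylsilyl ether of F1 | CCCCCCCCCCC[C@H](O[Si](C)(C)C(C)(C)C)CCC[C@@H]1C[C@H](C[C@@H](O[Si](C)(C)C(C)(C)C)C[C@H](OC(=O)c2ccccc2)CC#C[Si](C)(C)C)O[C@H](C)O1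
F3 | step 13 | homopropargylic C5 alcohol with terminal alkyne and C7 silyl ether | CCCCCCCCCCC[C@H](O[Si](C)(C)C(C)(C)C)CCC[C@@H]1C[C@H](C[C@@H](O[Si](C)(C)C(C)(C)C)C[C@H](O)CC#C)O[C@H](C)O1
F4 | step 13 | homoallylic C5 alcohol with terminal alkene and C7 silyl ether | CCCCCCCCCCC[C@H](O[Si](C)(C)C(C)(C)C)CCC[C@@H]1C[C@H](C[C@@H](O[Si](C)(C)C(C)(C)C)C[C@H](O)CC=C)O[C@H](C)O1
F5 | step 13 | (5S) acrylate ester (C5 inverted) | CCCCCCCCCCC[C@H](O[Si](C)(C)C(C)(C)C)CCC[C@@H]1C[C@H](C[C@@H](O[Si](C)(C)C(C)(C)C)C[C@@H](OC(=O)C=C)CC=C)O[C@H](C)O1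
F6 | step 13 | lactone with C7 and C15 silyl ethers and C9/C11 ethylidene acetal | CCCCCCCCCCC[C@H](O[Si](C)(C)C(C)(C)C)CCC[C@@H]1C[C@H](C[C@@H](O[Si](C)(C)C(C)(C)C)C[C@@H]2CC=CC(=O)O2)O[C@H](C)O1
F7 | step 8 | chloromethyl aldol adduct (C5 carbinol, C7 ketone, chloride on C4) | CCCCCCCCCCC[C@H](O[Si](C)(C)C(C)(C)C)CCC[C@@H]1C[C@H](CC(=O)C[C@H](O)CCl)O[C@H](C)O1
F8 | step 8 | C5/C7 anti diol with chloride on C4 | CCCCCCCCCCC[C@H](O[Si](C)(C)C(C)(C)C)CCC[C@@H]1C[C@H](C[C@@H](O)C[C@H](O)CCl)O[C@H](C)O1
F9 | step 8 | C4–C5 epoxide with free C7 alcohol | CCCCCCCCCCC[C@H](O[Si](C)(C)C(C)(C)C)CCC[C@@H]1C[C@H](C[C@@H](O)C[C@H]2CO2)O[C@H](C)O1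
F10 | step 12 | terminal alkene with C5,C7-cyclic sulfate | CCCCCCCCCCC[C@H](O[Si](C)(C)C(C)(C)C)CCC[C@@H]1C[C@H](C[C@@H]2C[C@@H](CC=C)OS(=O)(=O)O2)O[C@H](C)O1
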